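**Retrosynthetic overview**
1. Atom labels: C1 = bridgehead bearing the isobutyryl group, C2 = ring ketone next to it, C4 = carbinol carbon, C3 = exocyclic enone carbonyl on C4, C5 = prenylated bridgehead, C6–C7–C8 = CH2–CH(prenyl)–CMe2, C9 = one-carbon ketone bridge (prenyl = 3-methylbut-2-enyl).
2. Enabling feature: in the five-membered ring C1–C2–C4–C5–C9, carbinol C4 carries its OH between ring ketone C2 and exocyclic carbonyl C3, which is an α-ketol. Moving C2 back from C4 to C3 re-expands this ring to the six-membered ring A (C1–C2–C3–C4–C5–C9) of a bicyclo[3.3.1]nonane C3-alkoxide. Cutting C3–CH= then gives a 2,3,4,9-tetraone and a (Z)-vinyl dianion.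
3. Tetraone ⇒ 2,4,9-trione (oxidation of the C3 methylene) ⇒ bridgehead C1 acylation and twofold allyl-to-prenyl cross metathesis on a bicyclic vinylogous ester.
4. Bicyclic vinylogous ester ⇒ C1–C8 disconnection (cationic cyclisation, removes ring B and the whole bridged system) ⇒ symmetric 4,4-dialkyl-3,5-dimethoxycyclohexadienone ⇒ dearomative allylation of a phenol. The phenol side chain (C6–C8, stereocentre C7) comes from an Evans benzylation.
5. Ring order: ring A (arene of the starting aldehyde, dearomatised in step 8), ring B = C1–C8–C7–C6–C5–C9 (step 9), contraction of ring A from six to five atoms (step 16).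

Key step: step 16

Remark: the (Z)-γ-hydroxy enone of the target may equilibrate with its five-membered lactol. The open form of the target structure is taken as the product, and enolisable 20 is drawn as its triketo tautomer.

**Step 1**
Reactants: 1 4-hydroxy-2,6-dimethoxybenzaldehyde
Product: 2 4-formyl-3,5-dimethoxyphenyl pivalate
Conditions: PivCl, Et3N, DMAP (cat.), CH2Cl2, 0 → 23 °C
Reagents that add atoms: pivaloyl chloride CC(C)(C)C(=O)Cl
Why: Standard DMAP-catalysed O-acylation of a phenol; the hindered, electron-withdrawing pivalate tames the benzylic halide made in step 3 and resists the enolate of step 5.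

**Step 2**
Reactants: 2 4-formyl-3,5-dimethoxyphenyl pivalate
Product: 3 4-(hydroxymethyl)-3,5-dimethoxyphenyl pivalate
Conditions: NaBH4, MeOH/THF, 0 °C
Reagents that add atoms: none
Why: Chemoselective borohydride reduction of the aldehyde, to which the aryl pivalate is inert at 0 °C.

**Step 3**
Reactants: 3 4-(hydroxymethyl)-3,5-dimethoxyphenyl pivalate
Product: 4 4-(bromomethyl)-3,5-dimethoxyphenyl pivalate
Conditions: PBr3, Et2O, 0 °C
Reagents that add atoms: phosphorus tribromide BrP(Br)Br
Why: Bromide displacement on the phosphite ester of a benzylic alcohol, mild enough for the electron-rich ring; 4 should be used without storage.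

**Step 4**
Reactants: 5 (S)-4-benzyloxazolidin-2-one; 6 pent-4-enoyl chloride
Product: 8 (S)-4-benzyl-3-(pent-4-enoyl)oxazolidin-2-one, via N-lithio oxazolidinone 7 (not isolated)
Conditions: n-BuLi, THF, −78 °C; then 6, −78 → 0 °C
Reagents that add atoms: none
Why: N-Acylation of the lithiated oxazolidinone by an acid chloride, the standard loading of the Evans auxiliary, which leaves its stereocentre untouched.

**Step 5**
Reactants: 8 (S)-4-benzyl-3-(pent-4-enoyl)oxazolidin-2-one; 4 4-(bromomethyl)-3,5-dimethoxyphenyl pivalate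
Product: 10 (S)-4-benzyl-3-[(R)-2-(2,6-dimethoxy-4-pivaloyloxybenzyl)pent-4-enoyl]oxazolidin-2-one, via sodium Z-enolate 9 (not isolated)
Conditions: NaN(SiMe3)2, THF, −78 °C; then 4, −78 → −20 °C
Reagents that add atoms: none
Why: Evans asymmetric alkylation, in which the chelated Z-enolate is benzylated on the face opposite to the benzyl group of the auxiliary and C7 is set as R, the only stereocentre brought in from outside.

**Step 6**
Reactants: 10 (S)-4-benzyl-3-[(R)-2-(2,6-dimethoxy-4-pivaloyloxybenzyl)pent-4-enoyl]oxazolidin-2-one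
Product: 11 methyl (R)-2-(4-hydroxy-2,6-dimethoxybenzyl)pent-4-enoate
Conditions: NaOMe, MeOH/THF, 0 °C; AcOH quench
Reagents that add atoms: sodium methoxide [Na+].[O-]C
Why: Methoxide transesterification cleaves the exocyclic imide carbonyl and the aryl pivalate in one operation, and short contact at 0 °C should avoid epimerisation of the α-stereocentre.

**Step 7**
Reactants: 11 methyl (R)-2-(4-hydroxy-2,6-dimethoxybenzyl)pent-4-enoate
Product: 12 4-[(R)-2-(2-hydroxypropan-2-yl)pent-4-enyl]-3,5-dimethoxyphenol
Conditions: MeMgBr (excess), THF, 0 → 23 °C; aq. NH4Cl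
Reagents that add atoms: methylmagnesium bromide C[Mg]Br
Why: Double Grignard addition to the ester gives the tertiary alcohol that already holds the C8 gem-dimethyl group and will be the source of the C8 cation; C7 is not touched.

**Step 8**
Reactants: 12 4-[(R)-2-(2-hydroxypropan-2-yl)pent-4-enyl]-3,5-dimethoxyphenol
Product: 13 4-allyl-4-[(R)-2-(2-hydroxypropan-2-yl)pent-4-enyl]-3,5-dimethoxycyclohexa-2,5-dienone
Conditions: allyl methyl carbonate, Pd(OAc)2 (cat.), PPh3 (cat.), Ti(OiPr)4 (cat.), toluene, 50 °C
Reagents that add atoms: allyl methyl carbonate C=CCOC(=O)OC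
Why: Tsuji–Trost dearomative para-allylation of a 4-alkyl-3,5-dimethoxyphenol, in which O-allylation is reversible under zerovalent palladium while C-allylation is not; the new quaternary carbon C5 is not yet stereogenic because ring A is symmetric.

**Step 9**
Reactants: 13 4-allyl-4-[(R)-2-(2-hydroxypropan-2-yl)pent-4-enyl]-3,5-dimethoxycyclohexa-2,5-dienone
Product: 14 (1R,5S,7R)-5,7-diallyl-4-methoxy-8,8-dimethylbicyclo[3.3.1]non-3-ene-2,9-dione
Conditions: HCO2H, 23 °C
Reagents that add atoms: none
Why: Biomimetic cationic cyclisation in which formic acid ionises the tertiary alcohol, capture at oxygen stays reversible, and one of the two diastereotopic methoxy-enone carbons traps the C8 cation through a chair transition state with the C7 allyl group equatorial, so that C7 sets C1 and C5 and loss of methanol gives the C9 ketone (monosubstituted allyl groups are not protonated).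

**Step 10**
Reactants: 14 (1R,5S,7R)-5,7-diallyl-4-methoxy-8,8-dimethylbicyclo[3.3.1]non-3-ene-2,9-dione
Product: 15 (1R,5S,7R)-4-methoxy-8,8-dimethyl-5,7-diprenylbicyclo[3.3.1]non-3-ene-2,9-dione
Conditions: second-generation Grubbs catalyst (cat.), 2-methylbut-2-ene/CH2Cl2, 40 °C
Reagents that add atoms: 2-methylbut-2-ene CC=C(C)C
Why: Twofold olefin cross metathesis turns both terminal allyl groups into prenyl groups, while the trisubstituted vinylogous ester alkene is inert.

**Step 11**
Reactants: 15 (1R,5S,7R)-4-methoxy-8,8-dimethyl-5,7-diprenylbicyclo[3.3.1]non-3-ene-2,9-dione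
Product: 17 (1S,5S,7R)-4-methoxy-8,8-dimethyl-5,7-diprenyl-3-(trimethylsilyl)bicyclo[3.3.1]non-3-ene-2,9-dione (C1 descriptor changes by priority only), via C3-lithio vinylogous ester 16 (not isolated)
Conditions: LiN(iPr)2, Me3SiCl (in situ), THF, −78 °C
Reagents that add atoms: chlorotrimethylsilane C[Si](C)(C)Cl
Why: Vinylic α-deprotonation of the vinylogous ester with in situ silylation blocks C3, the most acidic C–H, before the bridgehead is addressed.

**Step 12**
Reactants: 17 (1S,5S,7R)-4-methoxy-8,8-dimethyl-5,7-diprenyl-3-(trimethylsilyl)bicyclo[3.3.1]non-3-ene-2,9-dione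
Product: 19 (1R,5S,7R)-1-isobutyryl-4-methoxy-8,8-dimethyl-5,7-diprenyl-3-(trimethylsilyl)bicyclo[3.3.1]non-3-ene-2,9-dione, via C1-lithio bridgehead anion 18 (not isolated)
Conditions: lithium 2,2,6,6-tetramethylpiperidide, THF, −78 → −20 °C; then i-PrCOCl, −78 °C
Reagents that add atoms: isobutyryl chloride CC(C)C(=O)Cl
Why: Bridgehead lithiation–acylation of a bicyclo[3.3.1]nonane-2,9-dione, in which the carbanion flanked by C2=O and C9=O is acylated with retention because the cage allows no inversion.

**Step 13**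
Reactants: 19 (1R,5S,7R)-1-isobutyryl-4-methoxy-8,8-dimethyl-5,7-diprenyl-3-(trimethylsilyl)bicyclo[3.3.1]non-3-ene-2,9-dione
Product: 20 (1R,5S,7R)-1-isobutyryl-8,8-dimethyl-5,7-diprenylbicyclo[3.3.1]nonane-2,4,9-trione
Conditions: LiCl, DMSO, 120 °C; then 1 M HCl
Reagents that add atoms: none
Why: Krapcho-type SN2 demethylation of the vinylogous methyl ester by chloride, after which the 2-silyl-1,3-diketonate loses silicon by protodesilylation on acidic work-up.

**Step 14**
Reactants: 20 (1R,5S,7R)-1-isobutyryl-8,8-dimethyl-5,7-diprenylbicyclo[3.3.1]nonane-2,4,9-trione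
Product: 21 (1R,5R,7R)-1-isobutyryl-8,8-dimethyl-5,7-diprenylbicyclo[3.3.1]nonane-2,3,4,9-tetraone (C5 descriptor changes by priority only)
Conditions: Dess–Martin periodinane, pyridine, water-saturated CH2Cl2, 23 °C
Reagents that add atoms: water O
Why: Dess–Martin oxidation of the active methylene of a 1,3-dicarbonyl compound to the vicinal tricarbonyl compound (hydroxylation of the enol, then alcohol oxidation), a pentavalent iodine oxidant that leaves the prenyl alkenes alone.

**Step 15**
Reactants: 22 ethyl (Z)-3-iodoacrylate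
Product: 23 (Z)-4-iodo-2-methylbut-3-en-2-ol
Conditions: MeMgBr, Et2O, −78 → 0 °C; aq. NH4Cl
Reagents that add atoms: methylmagnesium bromide C[Mg]Br
Why: Double Grignard 1,2-addition to the ester gives the tertiary alcohol without touching the Z-iodoalkene.

**Step 16**
Reactants: 21 (1R,5R,7R)-1-isobutyryl-8,8-dimethyl-5,7-diprenylbicyclo[3.3.1]nonane-2,3,4,9-tetraone; 23 (Z)-4-iodo-2-methylbut-3-en-2-ol
Product: 27 target CNP0190794.1 = (1S,3R,5R,7S)-7-hydroxy-7-[(Z)-4-hydroxy-4-methylpent-2-enoyl]-4,4-dimethyl-1,3-bis(3-methylbut-2-enyl)-5-(2-methylpropanoyl)bicyclo[3.2.1]octane-6,8-dione, via dilithio Z-vinyl reagent 24 (not isolated), via C3 alkoxide adduct 25 (not isolated), via ring-contracted dialkoxide 26 (not isolated)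
Conditions: 23, t-BuLi (3 equiv per 23), Et2O, −78 °C; then 21 (dried by azeotrope with toluene), THF, −78 → 23 °C; AcOH, then pH 7 buffer
Reagents that add atoms: none
Why: Proposed new method: the configurationally stable (Z)-vinyllithium 24 adds to C3, the central, most electrophilic and only unhindered carbonyl of the vicinal triketone (C2 and C4 are shielded by the quaternary bridgeheads C1 and C5), and on warming alkoxide 25 undergoes an anionic α-ketol (acyloin) rearrangement in which acyl carbon C2 migrates from C3 to C4, so that C3 leaves the ring as the conjugated enone carbonyl and O4 becomes the carbinolate of 26. The closest known reactions are the addition of carbanions to the central carbonyl of vicinal tricarbonyl compounds, the benzilic ester rearrangement and the base- or magnesium-promoted ring contraction of humulones to isohumulones; their merger on a bicyclo[3.3.1]nonane-2,3,4,9-tetraone has no direct precedent. The five-membered ring C1–C2–C4–C5–C9 is closed by this 1,2-acyl shift (C2–C4 forms while C2–C3 breaks in a three-centre transition state, six-membered ring A loses one atom), and no other ring is made or broken. C4 is the only new stereocentre and is controlled by the cage: ring B is a chair whose axial H7 fills the space under ring A, so the fully substituted C3 of 25 must tip towards C9 (boat ring A) and is extruded on that side, which places the enoyl group syn to C9 and the hydroxyl group over ring B whichever C3 epimer is formed, and the reversibility of the shift favours the same, less crowded epimer. The step needs regioselectivity (C2 to C4, not C4 to C2): a tetrahedral C2 would create three contiguous fully substituted carbons C8–C1–C2 beside the isobutyryl group, whereas C4 lies next to C5 and the C6 methylene, and the gain of enone conjugation drives the shift forward. The alkene geometry is carried over with retention from 23, and the side-chain alkoxide can cap the new enone carbonyl as a lactolate, which shields it from isomerisation and from excess reagent until the buffered quench.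

**Compound list**
1 | 4-hydroxy-2,6-dimethoxybenzaldehyde | O=Cc1c(OC)cc(O)cc1OC | starting material
2 | 4-formyl-3,5-dimethoxyphenyl pivalate | CC(C)(C)C(=O)Oc1cc(OC)c(C=O)c(OC)c1 | intermediate
3 | 4-(hydroxymethyl)-3,5-dimethoxyphenyl pivalate | CC(C)(C)C(=O)Oc1cc(OC)c(CO)c(OC)c1 | intermediate
4 | 4-(bromomethyl)-3,5-dimethoxyphenyl pivalate | CC(C)(C)C(=O)Oc1cc(OC)c(CBr)c(OC)c1 | intermediate
5 | (S)-4-benzyloxazolidin-2-one | O=C1N[C@@H](Cc2ccccc2)CO1 | starting material
6 | pent-4-enoyl chloride | C=CCCC(=O)Cl | starting material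
7 | N-lithio-(S)-4-benzyloxazolidin-2-one | [Li]N1[C@@H](Cc2ccccc2)COC1=O | intermediate
8 | (S)-4-benzyl-3-(pent-4-enoyl)oxazolidin-2-one | C=CCCC(=O)N1[C@@H](Cc2ccccc2)COC1=O | intermediate
9 | sodium (Z)-enolate of 8 | C=CC/C=C(\O[Na])N1[C@@H](Cc2ccccc2)COC1=O | intermediate
10 | (S)-4-benzyl-3-[(R)-2-(2,6-dimethoxy-4-pivaloyloxybenzyl)pent-4-enoyl]oxazolidin-2-one | C=CC[C@H](Cc1c(OC)cc(OC(=O)C(C)(C)C)cc1OC)C(=O)N1[C@@H](Cc2ccccc2)COC1=O | intermediate
11 | methyl (R)-2-(4-hydroxy-2,6-dimethoxybenzyl)pent-4-enoate | C=CC[C@H](Cc1c(OC)cc(O)cc1OC)C(=O)OC | intermediate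
12 | 4-[(R)-2-(2-hydroxypropan-2-yl)pent-4-enyl]-3,5-dimethoxyphenol | C=CC[C@H](Cc1c(OC)cc(O)cc1OC)C(C)(C)O | intermediate
13 | 4-allyl-4-[(R)-2-(2-hydroxypropan-2-yl)pent-4-enyl]-3,5-dimethoxycyclohexa-2,5-dienone | C=CC[C@H](CC1(CC=C)C(OC)=CC(=O)C=C1OC)C(C)(C)O | intermediate
14 | (1R,5S,7R)-5,7-diallyl-4-methoxy-8,8-dimethylbicyclo[3.3.1]non-3-ene-2,9-dione | C=CC[C@@H]1C[C@]2(CC=C)C(=O)[C@@H](C(=O)C=C2OC)C1(C)C | intermediate
15 | (1R,5S,7R)-4-methoxy-8,8-dimethyl-5,7-diprenylbicyclo[3.3.1]non-3-ene-2,9-dione | CC(C)=CC[C@@H]1C[C@]2(CC=C(C)C)C(=O)[C@@H](C(=O)C=C2OC)C1(C)C | intermediate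
16 | C3-lithio derivative of 15 | CC(C)=CC[C@@H]1C[C@]2(CC=C(C)C)C(=O)[C@@H](C(=O)C([Li])=C2OC)C1(C)C | intermediate
17 | (1S,5S,7R)-4-methoxy-8,8-dimethyl-5,7-diprenyl-3-(trimethylsilyl)bicyclo[3.3.1]non-3-ene-2,9-dione | CC(C)=CC[C@@H]1C[C@]2(CC=C(C)C)C(=O)[C@@H](C(=O)C([Si](C)(C)C)=C2OC)C1(C)C | intermediate
18 | C1-lithio (bridgehead) derivative of 17 | CC(C)=CC[C@@H]1C[C@]2(CC=C(C)C)C(=O)[C@@]([Li])(C(=O)C([Si](C)(C)C)=C2OC)C1(C)C | intermediate
19 | (1R,5S,7R)-1-isobutyryl-4-methoxy-8,8-dimethyl-5,7-diprenyl-3-(trimethylsilyl)bicyclo[3.3.1]non-3-ene-2,9-dione | CC(C)=CC[C@@H]1C[C@]2(CC=C(C)C)C(=O)[C@@](C(=O)C(C)C)(C(=O)C([Si](C)(C)C)=C2OC)C1(C)C | intermediate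
20 | (1R,5S,7R)-1-isobutyryl-8,8-dimethyl-5,7-diprenylbicyclo[3.3.1]nonane-2,4,9-trione | CC(C)=CC[C@@H]1C[C@]2(CC=C(C)C)C(=O)[C@@](C(=O)C(C)C)(C(=O)CC2=O)C1(C)C | intermediate
21 | (1R,5R,7R)-1-isobutyryl-8,8-dimethyl-5,7-diprenylbicyclo[3.3.1]nonane-2,3,4,9-tetraone | CC(C)=CC[C@@H]1C[C@]2(CC=C(C)C)C(=O)[C@@](C(=O)C(C)C)(C(=O)C(=O)C2=O)C1(C)C | intermediate
22 | ethyl (Z)-3-iodoacrylate | CCOC(=O)/C=C\I | starting material
23 | (Z)-4-iodo-2-methylbut-3-en-2-ol | CC(C)(O)/C=C\I | intermediate
24 | dilithio reagent, lithium (Z)-4-lithio-2-methylbut-3-en-2-olate | [Li]/C=C\C(C)(C)O[Li] | intermediate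
25 | dilithium salt of the C3 adduct (bicyclo[3.3.1]nonane, alkenyl group on the C9 side) | CC(C)=CC[C@@H]1C[C@]2(CC=C(C)C)C(=O)[C@@](C(=O)C(C)C)(C(=O)[C@@](O[Li])(/C=C\C(C)(C)O[Li])C2=O)C1(C)C | intermediate
26 | dilithium dialkoxide of the target (bicyclo[3.2.1]octane) | CC(C)=CC[C@@H]1C[C@]2(CC=C(C)C)C(=O)[C@@](C(=O)C(C)C)(C(=O)[C@@]2(O[Li])C(=O)/C=C\C(C)(C)O[Li])C1(C)C | intermediate
27 | CNP0190794.1, (1S,3R,5R,7S)-7-hydroxy-7-[(Z)-4-hydroxy-4-methylpent-2-enoyl]-4,4-dimethyl-1,3-bis(3-methylbut-2-enyl)-5-(2-methylpropanoyl)bicyclo[3.2.1]octane-6,8-dione | CC(C)=CC[C@@H]1C[C@]2(CC=C(C)C)C(=O)[C@@](C(=O)C(C)C)(C(=O)[C@@]2(O)C(=O)/C=C\C(C)(C)O)C1(C)C | target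

**Step count**
- Total step count: 16.
- Longest linear sequence: 14 (steps 1–3, 5–14 and 16).

**Steps most likely to fail**

1. **Step 16.**
- What may go wrong:
  - migration of the acyl group to oxygen instead of carbon, which enlarges the ring;
  - retro-Claisen loss of the isobutyryl group in the basic medium;
  - migration in the wrong direction;
  - Z-to-E isomerisation of the enone.
- Fallback: it sets out from 21 and comes back at 27, and every operation is of a known type.
  - 2-Methylbut-3-yn-2-ol is doubly deprotonated with n-BuLi to the dilithio acetylide F1.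
  - This is added to 21 at −78 °C and quenched cold with AcOH, so that the neutral propargylic C3 carbinol F2 is isolated before any migration.
  - The acyloin shift is then run as a separate, reversible step under the magnesium-salt conditions of the hop-acid isomerisation (MgCl2, Et3N, CH2Cl2) to give the conjugated ynone F3.
  - Semihydrogenation over Pd/CaCO3 poisoned with Pb(OAc)2 and quinoline sets the Z-alkene and gives 27.

2. **Step 12.**
- What may go wrong: incomplete deprotonation of the bridgehead next to the gem-dimethyl carbon, and proton transfer from the acid chloride (dehydrochlorination) in place of acylation of the hindered carbanion.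
- Fallback: it sets out from 17 and comes back at 19.
  - The anion 18 is trapped with the small electrophile iodine to give the bridgehead iodide F4.
  - Iodine–magnesium exchange with i-PrMgCl gives the bridgehead Grignard reagent F5.
  - This adds to isobutyraldehyde to give the bridgehead carbinol F6; the epimers at the carbinol carbon are of no consequence.
  - Dess–Martin oxidation then gives 19.

3. **Step 14.**
- What may go wrong: stalling at the stage of C3 oxygenation, hydration of the product, and oxidative C–C cleavage of the tricarbonyl unit.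
- Fallback: it sets out from 20 and comes back at 21.
  - Base-catalysed Ehrlich–Sachs condensation of the C3 methylene with 4-nitroso-N,N-dimethylaniline (piperidine cat., EtOH) gives the C3 anil F7.
  - Cold dilute H2SO4 in a two-phase system with Et2O hydrolyses it to 21.

**Further compounds**
F1 | step 16 | dilithio acetylide of 2-methylbut-3-yn-2-ol | [Li]C#CC(C)(C)O[Li]
F2 | step 16 | propargylic C3 carbinol, 3-hydroxy-3-(3-hydroxy-3-methylbut-1-ynyl) derivative of the 2,4,9-trione | CC(C)=CC[C@@H]1C[C@]2(CC=C(C)C)C(=O)[C@@](C(=O)C(C)C)(C(=O)[C@@](O)(C#CC(C)(C)O)C2=O)C1(C)C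
F3 | step 16 | conjugated ynone, 2,3-didehydro analogue of the target side chain on the bicyclo[3.2.1]octane | CC(C)=CC[C@@H]1C[C@]2(CC=C(C)C)C(=O)[C@@](C(=O)C(C)C)(C(=O)[C@@]2(O)C(=O)C#CC(C)(C)O)C1(C)C
F4 | step 12 | bridgehead iodide, 1-iodo derivative of 17 | CC(C)=CC[C@@H]1C[C@]2(CC=C(C)C)C(=O)[C@@](I)(C(=O)C([Si](C)(C)C)=C2OC)C1(C)C
F5 | step 12 | bridgehead Grignard reagent, 1-chloromagnesio derivative of 17 | CC(C)=CC[C@@H]1C[C@]2(CC=C(C)C)C(=O)[C@@]([Mg]Cl)(C(=O)C([Si](C)(C)C)=C2OC)C1(C)C
F6 | step 12 | bridgehead carbinol, 1-(1-hydroxy-2-methylpropyl) derivative of 17 | CC(C)=CC[C@@H]1C[C@]2(CC=C(C)C)C(=O)[C@@](C(O)C(C)C)(C(=O)C([Si](C)(C)C)=C2OC)C1(C)C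
F7 | step 14 | C3 anil, 3-[4-(dimethylamino)phenylimino] derivative of 20 | CC(C)=CC[C@@H]1C[C@]2(CC=C(C)C)C(=O)[C@@](C(=O)C(C)C)(C(=O)C(=Nc3ccc(N(C)C)cc3)C2=O)C1(C)C
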